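Assumption: the target SMILES contains no stereocentre, stereogenic axis or stereogenic double bond. Vidalol A is therefore achiral, there is no enantiomer to select, and no stereocontrol step is needed.

**Retrosynthetic overview**
1. Vidalol A comes from its pentamethyl ether by a final five-fold O-demethylation. That ether comes from the ring B debromo compound by NBS monobromination at one of two equivalent ring B positions.
2. The key disconnection is the ring A aryl–CH2 bond. The CH2 carbon is the carbonyl carbon of 2,4,6-trimethoxybenzaldehyde, used as its NH2-hydrazone (a benzyl carbanion equivalent). It is joined to a C–Br carbon of ring A with loss of N2, so two natively electrophilic carbons become bonded.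
3. The ring A partner is 1,2,3-tribromo-4,5-dimethoxybenzene. Only its least hindered terminal bromide is consumed, and the two that remain are the ring A bromines of the target. It is made from guaiacol by tribromination and O-methylation.
4. No ring is formed. Ring A is bought as guaiacol and ring B as the trimethoxybenzaldehyde.

**Route**

Step 1
Reactants: 1 guaiacol (2-methoxyphenol)
Product: 2 2,3,4-tribromo-6-methoxyphenol (4,5,6-tribromoguaiacol)
Conditions: Br2 (3.1 equiv), AcOH, 10 °C → rt, 16 h
Reagents that add atoms: bromine, BrBr
Why: Electrophilic aromatic bromination, in which the free OH sends two bromines to its para and ortho positions and the OMe sends the third to its own para position, while the remaining C–H (ortho to OMe, meta to OH) reacts much more slowly, so the reaction stops at the contiguous tribromide.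

Step 2
Reactants: 2 2,3,4-tribromo-6-methoxyphenol
Product: 3 1,2,3-tribromo-4,5-dimethoxybenzene (3,4,5-tribromoveratrole)
Conditions: MeI (1.5 equiv), K2CO3 (2 equiv), acetone, reflux
Reagents that add atoms: iodomethane, CI
Why: Williamson ether synthesis on an acidic bromophenol, which removes the phenoxide that would otherwise deactivate the para C–Br toward oxidative addition and leaves all five oxygens under a single protecting group.

Step 3
Reactants: 3 1,2,3-tribromo-4,5-dimethoxybenzene; 4 2,4,6-trimethoxybenzaldehyde
Product: 7 2-[(2,3-dibromo-4,5-dimethoxyphenyl)methyl]-1,3,5-trimethoxybenzene, via trimethoxybenzaldehyde hydrazone 5 (not isolated), via diarylmethyl diazene 6 (not isolated)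
Conditions: 4, N2H4·H2O (1.2 equiv), THF, 50 °C, 4 Å MS; then add to 3 (1.5 equiv), Ni(cod)2 (10 mol %), PMe3 (20 mol %), LiOtBu (2 equiv), DBU (1 equiv), THF, 60 °C
Reagents that add atoms: hydrazine hydrate, NN.O (its two nitrogens are carried in 5 and 6 and leave as N2; only hydrogen stays in 7)
Why: Proposed new method: the closest known reaction type is the nickel-catalysed cross-coupling of N-unsubstituted aldehyde hydrazones with aryl bromides (hydrazone as benzyl carbanion equivalent, Wolff–Kishner-type loss of N2), here asked for the first time to choose one of three C–Br bonds: zerovalent nickel should insert into the terminal C–Br of 3 that has an ortho hydrogen (the other two are flanked on both sides, in line with the terminal selectivity of couplings on 1,2,3-trihaloarenes), the lithiated hydrazone 5 binds the divalent arylnickel bromide and reductively eliminates through carbon to give diazene 6, which loses N2 under base and is protonated to 7, so a former carbonyl carbon and a former C–Br carbon, both electrophilic by nature, become bonded and no stereocentre remains.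

Step 4
Reactants: 7 2-[(2,3-dibromo-4,5-dimethoxyphenyl)methyl]-1,3,5-trimethoxybenzene
Product: 8 2-bromo-4-[(2,3-dibromo-4,5-dimethoxyphenyl)methyl]-1,3,5-trimethoxybenzene
Conditions: NBS (1.0 equiv), MeCN, 0 °C, dark
Reagents that add atoms: N-bromosuccinimide, O=C1CCC(=O)N1Br
Why: Electrophilic aromatic bromination, in which the two free ring B positions are equivalent and each is activated by three methoxy groups, ring A is deactivated by two bromines, and the first ring B bromine slows a second attack enough for one equivalent of NBS to stop at the monobromide.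

Step 5
Reactants: 8 2-bromo-4-[(2,3-dibromo-4,5-dimethoxyphenyl)methyl]-1,3,5-trimethoxybenzene
Product: 9 vidalol A, 2-bromo-4-[(2,3-dibromo-4,5-dihydroxyphenyl)methyl]benzene-1,3,5-triol
Conditions: BBr3 (8 equiv), CH2Cl2, −78 °C → rt, 16 h; then ice/H2O
Reagents that add atoms: none
Why: Lewis-acid aryl methyl ether cleavage, in which BBr3 binds each OMe, bromide removes the methyl group by SN2 and aqueous work-up frees the five phenols, while the aryl bromides and the diarylmethane link are left intact at or below room temperature, as in the usual end-game for bromophenol natural products.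

**Compound list**
1 | guaiacol (2-methoxyphenol) | COc1ccccc1O | starting material
2 | 2,3,4-tribromo-6-methoxyphenol (4,5,6-tribromoguaiacol) | COc1cc(Br)c(Br)c(Br)c1O | intermediate
3 | 1,2,3-tribromo-4,5-dimethoxybenzene | COc1cc(Br)c(Br)c(Br)c1OC | intermediate
4 | 2,4,6-trimethoxybenzaldehyde | COc1cc(OC)c(C=O)c(OC)c1 | starting material
5 | (E)-(2,4,6-trimethoxybenzylidene)hydrazine (NH2-hydrazone of 4, not isolated) | COc1cc(OC)c(/C=N/N)c(OC)c1 | intermediate
6 | [(2,3-dibromo-4,5-dimethoxyphenyl)(2,4,6-trimethoxyphenyl)methyl]diazene (racemic, transient, not isolated) | COc1cc(OC)c(C(N=N)c2cc(OC)c(OC)c(Br)c2Br)c(OC)c1 | intermediate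
7 | 2-[(2,3-dibromo-4,5-dimethoxyphenyl)methyl]-1,3,5-trimethoxybenzene | COc1cc(OC)c(Cc2cc(OC)c(OC)c(Br)c2Br)c(OC)c1 | intermediate
8 | 2-bromo-4-[(2,3-dibromo-4,5-dimethoxyphenyl)methyl]-1,3,5-trimethoxybenzene | COc1cc(OC)c(Cc2cc(OC)c(OC)c(Br)c2Br)c(OC)c1Br | intermediate
9 | vidalol A, 2-bromo-4-[(2,3-dibromo-4,5-dihydroxyphenyl)methyl]benzene-1,3,5-triol (achiral) | Oc1cc(Cc2c(O)cc(O)c(Br)c2O)c(Br)c(Br)c1O | target

**Total step count:** 5
**Longest linear sequence:** 5 steps (1 → 2 → 3 → 7 → 8 → 9). Compound 4 is bought and enters at step 3.

**Three steps most likely to fail**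

**Step 3 (key coupling).**
- Risks: a small-phosphine nickel catalyst may attack the central or the OMe-flanked C–Br, particularly if an electron-transfer pathway favours loss of the strained central bromine. It may also over-couple or hydrodebrominate. The hydrazone flanked by two ortho methoxy groups is hindered and may form the azine or undergo N-arylation instead.
- Fallback: this sets out from 3 and 4 and comes back at 7. It removes low-valent metal from the C–C bond-forming event.
 - Compound 4 with TsNHNH2 in MeOH at 60 °C gives (E)-2,4,6-trimethoxybenzaldehyde N-tosylhydrazone F1.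
 - Compound 3 undergoes a sterically governed Miyaura-type borylation of the same terminal C–Br (B2(OH)4, Pd(OAc)2, XPhos, KOAc, EtOH, 80 °C). This gives (2,3-dibromo-4,5-dimethoxyphenyl)boronic acid F2, whose regiochemistry can be checked and purified before the union.
 - Heating F1 and F2 with K2CO3 in dioxane at 110 °C (metal-free Barluenga–Valdés reductive coupling) releases 2-(diazomethyl)-1,3,5-trimethoxybenzene F3, whose nucleophilic carbon attacks boron.
 - A 1,2-aryl shift with loss of N2 gives [(2,3-dibromo-4,5-dimethoxyphenyl)(2,4,6-trimethoxyphenyl)methyl]boronic acid F4, and protodeboronation in the same flask delivers 7 with both aryl bromides untouched.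

**Step 4 (monobromination).**
- Risk: the second ring B position is still strongly activated, so mixtures of 7, 8 and the ring B dibromide are possible and hard to separate.
- Fallback: this sets out from 4 and comes back at 8. Ring B is brominated before the coupling.
 - The formyl group tempers ring B, so NBS (1.0 equiv, MeCN, rt) stops cleanly at 3-bromo-2,4,6-trimethoxybenzaldehyde F5.
 - N2H4·H2O converts F5 into (E)-(3-bromo-2,4,6-trimethoxybenzylidene)hydrazine F6.
 - The nickel coupling of step 3 with 3 then gives 8 directly, through [(3-bromo-2,4,6-trimethoxyphenyl)(2,3-dibromo-4,5-dimethoxyphenyl)methyl]diazene F7.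
 - The ring B C–Br sits between two methoxy groups on the more electron-rich ring, so it should undergo oxidative addition more slowly than the terminal C–Br of 3.

**Step 5 (five-fold demethylation).**
- Risks: the emerging bromophloroglucinol ring protonates easily. The HBr formed can therefore cause protodebromination or bromine migration on ring B, or acid cleavage of the benzyl–phloroglucinol bond.
- Fallback: this sets out from 7 and comes back at 9. The order of the last two operations is reversed, so the labile ring B C–Br never meets BBr3.
 - BBr3 (CH2Cl2, −78 °C → rt) on 7 gives 2-[(2,3-dibromo-4,5-dihydroxyphenyl)methyl]benzene-1,3,5-triol F8.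
 - The phloroglucinol ring of F8 is far more nucleophilic than the dibromocatechol ring. It is monobrominated with NBS (1.0 equiv, THF, −78 °C) to give 9.

**Further compounds**
F1 | step 3 | (E)-2,4,6-trimethoxybenzaldehyde N-tosylhydrazone | COc1cc(OC)c(/C=N/NS(=O)(=O)c2ccc(C)cc2)c(OC)c1
F2 | step 3 | (2,3-dibromo-4,5-dimethoxyphenyl)boronic acid | COc1cc(B(O)O)c(Br)c(Br)c1OC
F3 | step 3 | 2-(diazomethyl)-1,3,5-trimethoxybenzene | COc1cc(OC)c(C=[N+]=[N-])c(OC)c1
F4 | step 3 | [(2,3-dibromo-4,5-dimethoxyphenyl)(2,4,6-trimethoxyphenyl)methyl]boronic acid (racemic, transient) | COc1cc(OC)c(C(B(O)O)c2cc(OC)c(OC)c(Br)c2Br)c(OC)c1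
F5 | step 4 | 3-bromo-2,4,6-trimethoxybenzaldehyde | COc1cc(OC)c(C=O)c(OC)c1Br
F6 | step 4 | (E)-(3-bromo-2,4,6-trimethoxybenzylidene)hydrazine | COc1cc(OC)c(/C=N/N)c(OC)c1Br
F7 | step 4 | [(3-bromo-2,4,6-trimethoxyphenyl)(2,3-dibromo-4,5-dimethoxyphenyl)methyl]diazene (racemic, transient) | COc1cc(OC)c(C(N=N)c2cc(OC)c(OC)c(Br)c2Br)c(OC)c1Br
F8 | step 5 | 2-[(2,3-dibromo-4,5-dihydroxyphenyl)methyl]benzene-1,3,5-triol | Oc1cc(O)c(Cc2cc(O)c(O)c(Br)c2Br)c(O)c1
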